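**Plan**

- Retrosynthesis: the phenols are unmasked last (benzyl ethers). The C3 hydroxymethyl is traced back to a geminal diester at C3 and the C4 hydroxymethyl to a silyl ether. The oxolane is then cut at O1–C5 and C2–C3 into the C2=O1 unit of an aryl aldehyde and a cyclopropane made of C3, C4 and C5.
- Enabling feature: C5 is a benzylic carbon with a para-oxygenated aryl group (donor), and C3, in a 1,3-relationship to it across C4, carries a carbon that can be held at the carboxyl level (acceptor). C3–C4–C5 can therefore be stored as a donor–acceptor cyclopropane whose C3–C5 bond opens heterolytically, and C2–O1 is a masked 4-(benzyloxy)-3-methoxybenzaldehyde.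
- Forward order: two-carbon homologation of the aldehyde, amine-catalysed cyclopropanation with dimethyl bromomalonate, reduction and silylation, then ring expansion of the three-membered carbocycle to the oxolane by insertion of the aldehyde C=O. Dealkoxycarbonylation, reduction and deprotection follow.
- Stereochemistry: the organocatalytic cyclopropanation sets the future C4 and C5. In the ring expansion C5 is transferred with inversion (aryl cis to the C4 substituent) and C2 is set 2,5-cis. C3 is set last under thermodynamic control (substituent trans to both neighbours).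

Key step: step 5

Assumption: compounds 1 and 3 are purchased; the oxolane is numbered O1, C2 (carbon from the aldehyde partner), C3, C4, C5 (carbons from the cyclopropane), in which numbering the target is (2S,3R,4R,5R).

**Step 1**
Reactants: 1 4-(benzyloxy)-3-methoxybenzaldehyde
Product: 2 (E)-3-[4-(benzyloxy)-3-methoxyphenyl]prop-2-enal
Conditions: Ph3P=CHCHO (1.1 equiv), toluene, 80 °C
Reagents that add atoms: (triphenylphosphoranylidene)acetaldehyde, O=CC=P(c1ccccc1)(c1ccccc1)c1ccccc1
Why: Wittig olefination with a carbonyl-stabilised ylide should give the (E)-enal, with the ylide kept near one equivalent to limit a second homologation.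

**Step 2**
Reactants: 2 (E)-3-[4-(benzyloxy)-3-methoxyphenyl]prop-2-enal; 3 dimethyl bromomalonate
Product: 4 dimethyl (2R,3S)-2-formyl-3-[4-(benzyloxy)-3-methoxyphenyl]cyclopropane-1,1-dicarboxylate
Conditions: (S)-α,α-diphenylprolinol trimethylsilyl ether (20 mol%), 2,6-lutidine (1.1 equiv), CH2Cl2, 0 °C to rt
Reagents that add atoms: none
Why: Iminium-activated Michael-initiated ring closure: the CPh2OTMS group of the (S)-amine shields one face of the (E)-iminium ion, so the bromomalonate adds to the Si face of the β-carbon (3S), and the resulting enamine displaces bromide (3-exo-tet) to close the ring trans (2R).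

**Step 3**
Reactants: 4 dimethyl (2R,3S)-2-formyl-3-[4-(benzyloxy)-3-methoxyphenyl]cyclopropane-1,1-dicarboxylate
Product: 5 dimethyl (2R,3S)-2-(hydroxymethyl)-3-[4-(benzyloxy)-3-methoxyphenyl]cyclopropane-1,1-dicarboxylate
Conditions: NaBH4, MeOH, −20 to 0 °C; pH 7 buffer quench
Reagents that add atoms: none
Why: Borohydride reduction should take the aldehyde chemoselectively over the methyl esters, and low temperature with a neutral quench should keep the alcohol from lactonising onto the cis ester.

**Step 4**
Reactants: 5 dimethyl (2R,3S)-2-(hydroxymethyl)-3-[4-(benzyloxy)-3-methoxyphenyl]cyclopropane-1,1-dicarboxylate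
Product: 6 dimethyl (2R,3S)-3-[4-(benzyloxy)-3-methoxyphenyl]-2-{[tri(propan-2-yl)silyl]oxymethyl}cyclopropane-1,1-dicarboxylate
Conditions: TIPSCl, imidazole, DMF, 0 °C to rt
Reagents that add atoms: triisopropylsilyl chloride, CC(C)[Si](Cl)(C(C)C)C(C)C
Why: Standard silylation of a primary alcohol under non-acidic conditions; the bulky silyl ether blocks lactonisation and should survive the Lewis acid, chloride at 150 °C, methoxide and hydride used later.

**Step 5**
Reactants: 6 dimethyl (2R,3S)-3-[4-(benzyloxy)-3-methoxyphenyl]-2-{[tri(propan-2-yl)silyl]oxymethyl}cyclopropane-1,1-dicarboxylate; 1 4-(benzyloxy)-3-methoxybenzaldehyde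
Product: 8 dimethyl (2R,4R,5R)-2,5-bis[4-(benzyloxy)-3-methoxyphenyl]-4-{[tri(propan-2-yl)silyl]oxymethyl}oxolane-3,3-dicarboxylate, via oxocarbenium malonate zwitterion 7 (not isolated)
Conditions: 1 (2 equiv), AlCl3 (20 mol%), CH2Cl2, 0 °C to rt
Reagents that add atoms: none
Why: AlCl3 chelates the geminal diester of 6 and polarises the bond between the malonyl carbon and the benzylic carbon, so the carbonyl oxygen of 1 attacks the benzylic carbon from the rear in an SN2-like opening to give zwitterion 7, which closes by attack of the malonate carbon on the oxocarbenium carbon; overall the aldehyde C=O is inserted into one bond of the three-membered ring, which grows by two atoms to the oxolane. The closest known reaction type is the Lewis-acid-catalysed formal [3+2] cycloaddition of aldehydes to 2-arylcyclopropane-1,1-diesters, which is stereospecific for enantioenriched and for 2,3-trans-disubstituted cyclopropanes. The oxolane closes by an aldol-type, formally 5-endo-trig attack of the aluminium-bound malonate on the O-alkylated oxocarbenium ion. C5 arises from the (S)-benzylic carbon with inversion, which places its aryl group cis to the CH2OTIPS group at C4 (C4 is carried over unchanged), and C2 is set in the closure through an envelope transition state with both aryl groups pseudo-equatorial, which should give the 2,5-cis product. The step needs cleavage of the aryl-substituted ring bond only, clean inversion without a free benzylic cation, and no later epimerisation of the acid-labile 2,5-diaryl ether; these are secured by the benzylic donor (the CH2OTIPS-bearing carbon cannot stabilise charge), by the tight ion pair held at the chelated malonate, and by catalytic Lewis acid at low temperature with short contact time.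

**Step 6**
Reactants: 8 dimethyl (2R,4R,5R)-2,5-bis[4-(benzyloxy)-3-methoxyphenyl]-4-{[tri(propan-2-yl)silyl]oxymethyl}oxolane-3,3-dicarboxylate
Product: 10 methyl (2S,3S,4R,5R)-2,5-bis[4-(benzyloxy)-3-methoxyphenyl]-4-{[tri(propan-2-yl)silyl]oxymethyl}oxolane-3-carboxylate, via C3-epimeric monoester 9 (not isolated)
Conditions: LiCl, H2O, DMSO, 150 °C; then NaOMe (cat.), MeOH, rt
Reagents that add atoms: none
Why: Krapcho dealkoxycarbonylation (chloride SN2 at an ester methyl, loss of CO2, protonation) removes one ester; kinetic protonation anti to the C2 aryl and C4 CH2OTIPS groups should give mainly epimer 9, and methoxide then equilibrates C3 through the ester enolate to 10 with the ester trans to both neighbours, ring opening by β-elimination being the reverse of a 5-endo-trig closure and therefore slow.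

**Step 7**
Reactants: 10 methyl (2S,3S,4R,5R)-2,5-bis[4-(benzyloxy)-3-methoxyphenyl]-4-{[tri(propan-2-yl)silyl]oxymethyl}oxolane-3-carboxylate
Product: 11 [(2S,3R,4R,5R)-2,5-bis[4-(benzyloxy)-3-methoxyphenyl]-4-{[tri(propan-2-yl)silyl]oxymethyl}oxolan-3-yl]methanol
Conditions: LiAlH4, THF, 0 °C
Reagents that add atoms: none
Why: Hydride reduction of the ester to the primary alcohol at 0 °C should leave the silyl and benzyl ethers untouched and should not epimerise C3.

**Step 8**
Reactants: 11 [(2S,3R,4R,5R)-2,5-bis[4-(benzyloxy)-3-methoxyphenyl]-4-{[tri(propan-2-yl)silyl]oxymethyl}oxolan-3-yl]methanol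
Product: 12 [(2S,3R,4R,5R)-2,5-bis[4-(benzyloxy)-3-methoxyphenyl]oxolane-3,4-diyl]dimethanol
Conditions: Bu4NF, THF, 0 °C to rt
Reagents that add atoms: none
Why: Fluoride-mediated desilylation is non-acidic, so the two benzylic ring C–O bonds should not ionise.

**Step 9**
Reactants: 12 [(2S,3R,4R,5R)-2,5-bis[4-(benzyloxy)-3-methoxyphenyl]oxolane-3,4-diyl]dimethanol
Product: 13 4,4'-[(2S,3R,4R,5R)-3,4-bis(hydroxymethyl)oxolane-2,5-diyl]bis(2-methoxyphenol)
Conditions: H2 (1 atm), Pd/C, EtOAc, rt, stopped after uptake of 2 equiv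
Reagents that add atoms: none
Why: Hydrogenolysis of aryl benzyl ethers should be much faster than cleavage of the hindered secondary benzylic C–O bonds of the ring in a neutral, non-protic solvent.

**Compound list**

1 | 4-(benzyloxy)-3-methoxybenzaldehyde | COc1cc(C=O)ccc1OCc1ccccc1 | starting material
2 | (E)-3-[4-(benzyloxy)-3-methoxyphenyl]prop-2-enal | COc1cc(/C=C/C=O)ccc1OCc1ccccc1 | intermediate
3 | dimethyl bromomalonate (dimethyl 2-bromopropanedioate) | COC(=O)C(Br)C(=O)OC | starting material
4 | dimethyl (2R,3S)-2-formyl-3-[4-(benzyloxy)-3-methoxyphenyl]cyclopropane-1,1-dicarboxylate | COC(=O)C1(C(=O)OC)[C@H](C=O)[C@H]1c1ccc(OCc2ccccc2)c(OC)c1 | intermediate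
5 | dimethyl (2R,3S)-2-(hydroxymethyl)-3-[4-(benzyloxy)-3-methoxyphenyl]cyclopropane-1,1-dicarboxylate | COC(=O)C1(C(=O)OC)[C@H](CO)[C@H]1c1ccc(OCc2ccccc2)c(OC)c1 | intermediate
6 | dimethyl (2R,3S)-3-[4-(benzyloxy)-3-methoxyphenyl]-2-{[tri(propan-2-yl)silyl]oxymethyl}cyclopropane-1,1-dicarboxylate | COC(=O)C1(C(=O)OC)[C@H](CO[Si](C(C)C)(C(C)C)C(C)C)[C@H]1c1ccc(OCc2ccccc2)c(OC)c1 | intermediate
7 | ring-opened zwitterion (AlCl3-bound in the flask): dimethyl malonate carbanion carrying the (R)-CH(CH2OTIPS)–(R)-CH(aryl)–O+=CH(aryl) chain | COC(=O)[C-](C(=O)OC)[C@H](CO[Si](C(C)C)(C(C)C)C(C)C)[C@@H]([O+]=Cc1ccc(OCc2ccccc2)c(OC)c1)c1ccc(OCc2ccccc2)c(OC)c1 | intermediate (not isolated)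
8 | dimethyl (2R,4R,5R)-2,5-bis[4-(benzyloxy)-3-methoxyphenyl]-4-{[tri(propan-2-yl)silyl]oxymethyl}oxolane-3,3-dicarboxylate | COc1cc([C@H]2O[C@@H](c3ccc(OCc4ccccc4)c(OC)c3)[C@@H](CO[Si](C(C)C)(C(C)C)C(C)C)C2(C(=O)OC)C(=O)OC)ccc1OCc1ccccc1 | intermediate
9 | methyl (2S,3R,4R,5R)-2,5-bis[4-(benzyloxy)-3-methoxyphenyl]-4-{[tri(propan-2-yl)silyl]oxymethyl}oxolane-3-carboxylate (C3 epimer, ester cis to both neighbours) | COc1cc([C@H]2O[C@@H](c3ccc(OCc4ccccc4)c(OC)c3)[C@@H](CO[Si](C(C)C)(C(C)C)C(C)C)[C@H]2C(=O)OC)ccc1OCc1ccccc1 | intermediate (not isolated)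
10 | methyl (2S,3S,4R,5R)-2,5-bis[4-(benzyloxy)-3-methoxyphenyl]-4-{[tri(propan-2-yl)silyl]oxymethyl}oxolane-3-carboxylate | COc1cc([C@H]2O[C@@H](c3ccc(OCc4ccccc4)c(OC)c3)[C@@H](CO[Si](C(C)C)(C(C)C)C(C)C)[C@@H]2C(=O)OC)ccc1OCc1ccccc1 | intermediate
11 | [(2S,3R,4R,5R)-2,5-bis[4-(benzyloxy)-3-methoxyphenyl]-4-{[tri(propan-2-yl)silyl]oxymethyl}oxolan-3-yl]methanol | COc1cc([C@H]2O[C@@H](c3ccc(OCc4ccccc4)c(OC)c3)[C@@H](CO[Si](C(C)C)(C(C)C)C(C)C)[C@@H]2CO)ccc1OCc1ccccc1 | intermediate
12 | [(2S,3R,4R,5R)-2,5-bis[4-(benzyloxy)-3-methoxyphenyl]oxolane-3,4-diyl]dimethanol | COc1cc([C@H]2O[C@@H](c3ccc(OCc4ccccc4)c(OC)c3)[C@@H](CO)[C@@H]2CO)ccc1OCc1ccccc1 | intermediate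
13 | 4,4'-[(2S,3R,4R,5R)-3,4-bis(hydroxymethyl)oxolane-2,5-diyl]bis(2-methoxyphenol) | COc1cc([C@H]2O[C@@H](c3ccc(O)c(OC)c3)[C@@H](CO)[C@@H]2CO)ccc1O | target

**Totals**

Total step count: 9. Longest linear sequence: 9 steps (1 to 13); aldehyde 1 enters twice, in steps 1 and 5.

**Steps most likely to fail**

Step 5. The cyclopropane may ionise to a free, oxygen-stabilised benzylic cation, which would lose the stereochemical information at C5 and let the product drift to the more stable 4,5-trans series. The Lewis acid may also epimerise 8 at C2 or C5, or rear-side attack may be too hindered by the CH2OTIPS-bearing carbon. The fallback builds the oxolane by a different two-atom ring expansion, that of an oxirane; it sets out from 1 and comes back at 12. Reductive coupling of 1 with low-valent titanium (McMurry reaction; TiCl4, Zn, THF, reflux) should give (E)-1,2-bis[4-(benzyloxy)-3-methoxyphenyl]ethene F1. Epoxidation with dimethyldioxirane in acetone at 0 °C should give trans-2,3-bis[4-(benzyloxy)-3-methoxyphenyl]oxirane F2, racemic, whose stereocentres are erased in the next operation. Irradiation in MeCN with catalytic 1,4-dicyanonaphthalene (photoinduced electron transfer) cleaves the ring C–C bond to the W-shaped carbonyl ylide F3. This is trapped in a 1,3-dipolar cycloaddition by di-(1R,2S,5R)-menthyl fumarate to give the bis-menthyl (2S,3S,4S,5R)-2,5-bis[4-(benzyloxy)-3-methoxyphenyl]oxolane-3,4-dicarboxylate F4. The ylide geometry and the E alkene fix the 2,5-cis/3,4-trans relative configuration, and the auxiliary differentiates the two fumarate faces; which face it favours is not predicted here. The two diastereomers are separated by chromatography or crystallisation, and the antipodal menthyl ester is used should the unwanted one prevail. LiAlH4 in THF then reduces F4 to 12.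

Step 6. Equilibration at C3 may stall short of the trans,trans ester, β-elimination may open the C2–O1 bond at 150 °C, or the silyl ether may be lost and the free alcohol lactonise onto the C3 ester, locking a cis-3,4 arrangement. The fallback corrects C3 at the aldehyde oxidation level; it sets out from 9 (as its mixture with 10) and comes back at 11. LiAlH4 in THF at 0 °C reduces the mixture to 11 and its C3 epimer [(2S,3S,4R,5R)-2,5-bis[4-(benzyloxy)-3-methoxyphenyl]-4-{[tri(propan-2-yl)silyl]oxymethyl}oxolan-3-yl]methanol F5. Dess–Martin oxidation gives the aldehydes, the 2,3-cis-3,4-cis one being the (2S,3R,4R,5R)-oxolane-3-carbaldehyde F6. K2CO3 in MeOH at rt, acting on the much more acidic aldehyde α-proton, should converge the mixture on the trans,trans (2S,3S,4R,5R)-oxolane-3-carbaldehyde F7. NaBH4 in MeOH returns 11.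

Step 2. Conjugate addition to the deactivated iminium ion of the electron-rich enal may be slow, the amine may reopen the product cyclopropane, and the enantiomeric purity may erode. The fallback separates C–C bond formation from ring closure; it sets out from 2 and comes back at 4. Conjugate addition of dimethyl malonate to 2 with the same amine catalyst in EtOH should give dimethyl 2-[(1R)-1-[4-(benzyloxy)-3-methoxyphenyl]-3-oxopropyl]propanedioate F8. Bromination at the malonate carbon (NBS, cat. Mg(ClO4)2, MeCN) gives dimethyl 2-bromo-2-[(1S)-1-[4-(benzyloxy)-3-methoxyphenyl]-3-oxopropyl]propanedioate F9. 2,6-Lutidine with catalytic pyrrolidine then closes the ring through the enamine (3-exo-tet displacement of the tertiary bromide, trans) to 4.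

**Further compounds**

F1 | step 5 | (E)-1,2-bis[4-(benzyloxy)-3-methoxyphenyl]ethene | COc1cc(/C=C/c2ccc(OCc3ccccc3)c(OC)c2)ccc1OCc1ccccc1
F2 | step 5 | trans-2,3-bis[4-(benzyloxy)-3-methoxyphenyl]oxirane (racemic; (2S,3S) enantiomer drawn) | COc1cc([C@@H]2O[C@H]2c2ccc(OCc3ccccc3)c(OC)c2)ccc1OCc1ccccc1
F3 | step 5 | W-shaped carbonyl ylide from F2 | COc1cc(/C=[O+]/[CH-]c2ccc(OCc3ccccc3)c(OC)c2)ccc1OCc1ccccc1
F4 | step 5 | bis[(1R,2S,5R)-5-methyl-2-(propan-2-yl)cyclohexyl] (2S,3S,4S,5R)-2,5-bis[4-(benzyloxy)-3-methoxyphenyl]oxolane-3,4-dicarboxylate | COc1cc([C@H]2O[C@@H](c3ccc(OCc4ccccc4)c(OC)c3)[C@@H](C(=O)O[C@@H]5C[C@H](C)CC[C@H]5C(C)C)[C@@H]2C(=O)O[C@@H]6C[C@H](C)CC[C@H]6C(C)C)ccc1OCc1ccccc1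
F5 | step 6 | [(2S,3S,4R,5R)-2,5-bis[4-(benzyloxy)-3-methoxyphenyl]-4-{[tri(propan-2-yl)silyl]oxymethyl}oxolan-3-yl]methanol | COc1cc([C@H]2O[C@@H](c3ccc(OCc4ccccc4)c(OC)c3)[C@@H](CO[Si](C(C)C)(C(C)C)C(C)C)[C@H]2CO)ccc1OCc1ccccc1
F6 | step 6 | (2S,3R,4R,5R)-2,5-bis[4-(benzyloxy)-3-methoxyphenyl]-4-{[tri(propan-2-yl)silyl]oxymethyl}oxolane-3-carbaldehyde | COc1cc([C@H]2O[C@@H](c3ccc(OCc4ccccc4)c(OC)c3)[C@@H](CO[Si](C(C)C)(C(C)C)C(C)C)[C@H]2C=O)ccc1OCc1ccccc1
F7 | step 6 | (2S,3S,4R,5R)-2,5-bis[4-(benzyloxy)-3-methoxyphenyl]-4-{[tri(propan-2-yl)silyl]oxymethyl}oxolane-3-carbaldehyde | COc1cc([C@H]2O[C@@H](c3ccc(OCc4ccccc4)c(OC)c3)[C@@H](CO[Si](C(C)C)(C(C)C)C(C)C)[C@@H]2C=O)ccc1OCc1ccccc1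
F8 | step 2 | dimethyl 2-[(1R)-1-[4-(benzyloxy)-3-methoxyphenyl]-3-oxopropyl]propanedioate | COC(=O)C(C(=O)OC)[C@@H](CC=O)c1ccc(OCc2ccccc2)c(OC)c1
F9 | step 2 | dimethyl 2-bromo-2-[(1S)-1-[4-(benzyloxy)-3-methoxyphenyl]-3-oxopropyl]propanedioate | COC(=O)C(Br)(C(=O)OC)[C@@H](CC=O)c1ccc(OCc2ccccc2)c(OC)c1
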